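**Retrosynthetic overview**
1. Target ⇐ removal of two silyl groups ⇐ esterification of the C15 alcohol of a macrolactone with a silyl-protected (S)-3-hydroxy-2-methylpropanoic acid.
2. Macrolactone ⇐ key C7–C8 bond: an asymmetric chromium-mediated 2-(methoxycarbonyl)allylation within one chain. The allylic bromide becomes a nucleophilic β-acrylate (homoenolate-type) carbon that attacks the C8 aldehyde and sets C7 and C8.
3. Acyclic bromo aldehyde ⇐ acetal hydrolysis ⇐ cross-metathesis of a terminal alkene with methyl 2-(bromomethyl)acrylate.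
4. Triene ⇐ E-selective Horner–Wadsworth–Emmons olefination (C1=C10), reduction and silylation ⇐ Z-selective Wittig olefination of an α-silyloxy ketone (C4=C5).
5. Ring order: no ring before the key step; it closes the ten-membered carbocycle first (C–C) and the γ-lactone second (C–O) in the same flask.

Positions are given in germacrane numbering: C7/C8 ring fusion, C11–C13 α-methylene lactone, C14 on C10, C15 on C4.

The sense of induction in step 10 is not assigned in advance; the ligand enantiomer found to deliver the 7R,8S product is used.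

**Step 1**
Reactants: 1 methyl 5-bromo-4-oxopentanoate
Product: 3 methyl 5-hydroxy-4-oxopentanoate, via formate ester 2 (not isolated)
Conditions: HCO2Na (3 equiv), MeOH, reflux
Reagents that add atoms: sodium formate, [Na+].[O-]C=O
Why: SN2 displacement of the activated α-bromo ketone by formate, then transesterification of the formate ester by the solvent, gives the α-hydroxy ketone without touching the methyl ester.

**Step 2**
Reactants: 3 methyl 5-hydroxy-4-oxopentanoate
Product: 4 methyl 4-oxo-5-[(triethylsilyl)oxy]pentanoate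
Conditions: Et3SiCl, imidazole, CH2Cl2, 0 °C
Reagents that add atoms: chlorotriethylsilane, CC[Si](Cl)(CC)CC
Why: Routine silylation of the primary alcohol gives the α-silyloxy ketone needed for the directed olefination, with a silyl group labile enough to leave together with the acetal later.

**Step 3**
Reactants: 4 methyl 4-oxo-5-[(triethylsilyl)oxy]pentanoate; 5 (but-3-en-1-yl)triphenylphosphonium bromide
Product: 7 methyl (4Z)-4-{[(triethylsilyl)oxy]methyl}octa-4,7-dienoate, via phosphorus ylide 6 (not isolated)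
Conditions: 5, KN(SiMe3)2, THF, −78 °C; then 4, −78 °C to 0 °C
Reagents that add atoms: none
Why: Wittig olefination of an α-silyloxy ketone with a salt-free non-stabilised ylide is kinetically Z-selective (CH2OSi ends cis to the new chain), which sets the C4=C5 geometry, and the ketone reacts far faster than the ester.

**Step 4**
Reactants: 8 trimethyl phosphonoacetate; 9 2-bromo-1,1-dimethoxyethane
Product: 10 methyl 2-(dimethoxyphosphoryl)-4,4-dimethoxybutanoate
Conditions: NaH, NaI (cat.), DMF, 0 °C then 90 °C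
Reagents that add atoms: none
Why: SN2 C-alkylation of the stabilised phosphonoacetate anion (iodide catalysis offsets the sluggish α-halo acetal) gives the olefination reagent that carries C8 as a masked aldehyde.

**Step 5**
Reactants: 7 methyl (4Z)-4-{[(triethylsilyl)oxy]methyl}octa-4,7-dienoate; 10 methyl 2-(dimethoxyphosphoryl)-4,4-dimethoxybutanoate
Product: 12 methyl (2E,6Z)-2-(2,2-dimethoxyethyl)-6-{[(triethylsilyl)oxy]methyl}deca-2,6,9-trienoate, via aldehyde 11 (not isolated)
Conditions: i-Bu2AlH (1.1 equiv), CH2Cl2, −78 °C; then sodium salt of 10 (10, NaH, THF), −78 °C to rt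
Reagents that add atoms: none
Why: One-pot partial DIBAL reduction of the ester and Horner–Wadsworth–Emmons olefination of the released aldehyde gives the E-enoate (ester trans to the chain), which places C9 cis to C2 at C1=C10; the minor Z isomer is removed by chromatography.

**Step 6**
Reactants: 12 methyl (2E,6Z)-2-(2,2-dimethoxyethyl)-6-{[(triethylsilyl)oxy]methyl}deca-2,6,9-trienoate
Product: 13 (2E,6Z)-2-(2,2-dimethoxyethyl)-6-{[(triethylsilyl)oxy]methyl}deca-2,6,9-trien-1-ol
Conditions: i-Bu2AlH (2.5 equiv), CH2Cl2, −78 °C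
Reagents that add atoms: none
Why: DIBAL 1,2-reduction of the conjugated ester gives the C14 allylic alcohol; acetal, silyl ether and alkenes are inert.

**Step 7**
Reactants: 13 (2E,6Z)-2-(2,2-dimethoxyethyl)-6-{[(triethylsilyl)oxy]methyl}deca-2,6,9-trien-1-ol
Product: 14 (2E,6Z)-1-[(tert-butyldimethylsilyl)oxy]-2-(2,2-dimethoxyethyl)-6-{[(triethylsilyl)oxy]methyl}deca-2,6,9-triene
Conditions: t-BuMe2SiCl, imidazole, DMF, rt
Reagents that add atoms: tert-butylchlorodimethylsilane, CC(C)(C)[Si](C)(C)Cl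
Why: Silylation with the more acid-stable TBS group keeps the C14 oxygen masked while the C15 oxygen is later freed and acylated.

**Step 8**
Reactants: 14 (2E,6Z)-1-[(tert-butyldimethylsilyl)oxy]-2-(2,2-dimethoxyethyl)-6-{[(triethylsilyl)oxy]methyl}deca-2,6,9-triene; 15 methyl 2-(bromomethyl)acrylate
Product: 16 methyl (2Z,5Z,9E)-2-(bromomethyl)-10-{[(tert-butyldimethylsilyl)oxy]methyl}-12,12-dimethoxy-6-{[(triethylsilyl)oxy]methyl}dodeca-2,5,9-trienoate
Conditions: 15 (5 equiv), second-generation Hoveyda–Grubbs catalyst (10 mol %), 1,4-benzoquinone (10 mol %), CH2Cl2, 40 °C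
Reagents that add atoms: none
Why: Olefin cross-metathesis of the only monosubstituted alkene with an excess of the 1,1-disubstituted electron-poor acrylate (trisubstituted alkenes inert) gives the trisubstituted enoate with the chain trans to the ester, by analogy with cross-metathesis of methacrylates and α-methylene lactones.

**Step 9**
Reactants: 16 methyl (2Z,5Z,9E)-2-(bromomethyl)-10-{[(tert-butyldimethylsilyl)oxy]methyl}-12,12-dimethoxy-6-{[(triethylsilyl)oxy]methyl}dodeca-2,5,9-trienoate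
Product: 17 methyl (2Z,5Z,9E)-2-(bromomethyl)-10-{[(tert-butyldimethylsilyl)oxy]methyl}-6-(hydroxymethyl)-12-oxododeca-2,5,9-trienoate
Conditions: PPTS (0.3 equiv), acetone/H2O 10:1, 40 °C; used at once
Reagents that add atoms: water, O
Why: Mild acid-catalysed acetal hydrolysis frees the C8 aldehyde and also removes the labile primary triethylsilyl ether, while the much more acid-stable TBS ether survives.

**Step 10**
Reactants: 17 methyl (2Z,5Z,9E)-2-(bromomethyl)-10-{[(tert-butyldimethylsilyl)oxy]methyl}-6-(hydroxymethyl)-12-oxododeca-2,5,9-trienoate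
Product: 20 (3aR,5Z,9E,11aS)-10-{[(tert-butyldimethylsilyl)oxy]methyl}-6-(hydroxymethyl)-3-methylidene-3a,4,7,8,11,11a-hexahydrocyclodeca[b]furan-2(3H)-one, via allylchromium species 18 (not isolated), via hydroxy ester 19 (not isolated)
Conditions: CrCl2 (4 equiv), C2-symmetric 1,8-bis(4-isopropyl-4,5-dihydrooxazol-2-yl)-3,6-diphenyl-9H-carbazole (4.4 equiv, the enantiomer that leads to the 7R,8S series), i-Pr2NEt (4.4 equiv), THF, rt; 17 added over 12 h to 2 mM; aqueous work-up; then PPTS (cat.), CH2Cl2, rt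
Reagents that add atoms: none
Why: Proposed new method: two equivalents of ligated divalent chromium reduce the allylic C–Br bond to a γ-substituted 2-(methoxycarbonyl)allylchromium, so that C7, normally the electrophilic β-carbon of the acrylate, becomes nucleophilic (a homoenolate-type d3 synthon) and adds to the electrophilic aldehyde carbon C8 through a six-membered chair transition state in which the tether leaves both reacting carbons equatorially (anti addition, hence the trans ring fusion), the chiral tridentate carbazolide ligand shields one aldehyde face to give 7R,8S, and the γ-hydroxy ester then lactonises; the closest known reaction types are the enantioselective chromium-catalysed Nozaki–Hiyama–Kishi 2-(alkoxycarbonyl)allylation of aldehydes to α-methylene-γ-butyrolactones and achiral CrCl2-mediated macrocyclising Barbier closures of ten-membered germacranolide rings.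

**Step 11**
Reactants: 21 methyl (2S)-3-hydroxy-2-methylpropanoate
Product: 22 methyl (2S)-3-[(tert-butyldimethylsilyl)oxy]-2-methylpropanoate
Conditions: t-BuMe2SiCl, imidazole, CH2Cl2, rt
Reagents that add atoms: tert-butylchlorodimethylsilane, CC(C)(C)[Si](C)(C)Cl
Why: Silylation of the primary alcohol prevents self-condensation in the later esterification; the stereocentre is untouched.

**Step 12**
Reactants: 22 methyl (2S)-3-[(tert-butyldimethylsilyl)oxy]-2-methylpropanoate
Product: 23 (2S)-3-[(tert-butyldimethylsilyl)oxy]-2-methylpropanoic acid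
Conditions: LiOH·H2O, THF/H2O, 0 °C to rt; then aq. HCl to pH 4
Reagents that add atoms: lithium hydroxide, [Li+].[OH-]
Why: Mild saponification at low temperature cleaves the methyl ester without epimerising the α-stereocentre or removing the silyl ether.

**Step 13**
Reactants: 20 (3aR,5Z,9E,11aS)-10-{[(tert-butyldimethylsilyl)oxy]methyl}-6-(hydroxymethyl)-3-methylidene-3a,4,7,8,11,11a-hexahydrocyclodeca[b]furan-2(3H)-one; 23 (2S)-3-[(tert-butyldimethylsilyl)oxy]-2-methylpropanoic acid
Product: 24 [(3aR,5Z,9E,11aS)-10-{[(tert-butyldimethylsilyl)oxy]methyl}-3-methylidene-2-oxo-2,3,3a,4,7,8,11,11a-octahydrocyclodeca[b]furan-6-yl]methyl (2S)-3-[(tert-butyldimethylsilyl)oxy]-2-methylpropanoate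
Conditions: DCC, DMAP (cat.), CH2Cl2, 0 °C to rt
Reagents that add atoms: none
Why: Steglich esterification of the only free (primary allylic) alcohol is fast at 0 °C and does not disturb the α-methylene lactone or the acid stereocentre.

**Step 14**
Reactants: 24 [(3aR,5Z,9E,11aS)-10-{[(tert-butyldimethylsilyl)oxy]methyl}-3-methylidene-2-oxo-2,3,3a,4,7,8,11,11a-octahydrocyclodeca[b]furan-6-yl]methyl (2S)-3-[(tert-butyldimethylsilyl)oxy]-2-methylpropanoate
Product: 25 [(3aR,5Z,9E,11aS)-10-(hydroxymethyl)-3-methylidene-2-oxo-2,3,3a,4,7,8,11,11a-octahydrocyclodeca[b]furan-6-yl]methyl (2S)-3-hydroxy-2-methylpropanoate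
Conditions: HF·pyridine, THF/pyridine, 0 °C to rt
Reagents that add atoms: none
Why: Buffered fluoride desilylation removes both primary TBS ethers under conditions that leave the esters, the Michael-acceptor lactone and the 1,5-diene untouched.

**Compound list**
1 | methyl 5-bromo-4-oxopentanoate | COC(=O)CCC(=O)CBr | starting material
2 | methyl 5-(formyloxy)-4-oxopentanoate | COC(=O)CCC(=O)COC=O | intermediate
3 | methyl 5-hydroxy-4-oxopentanoate | COC(=O)CCC(=O)CO | intermediate
4 | methyl 4-oxo-5-[(triethylsilyl)oxy]pentanoate | COC(=O)CCC(=O)CO[Si](CC)(CC)CC | intermediate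
5 | (but-3-en-1-yl)triphenylphosphonium bromide | C=CCC[P+](c1ccccc1)(c1ccccc1)c1ccccc1.[Br-] | starting material
6 | but-3-enylidene(triphenyl)phosphorane | C=CCC=P(c1ccccc1)(c1ccccc1)c1ccccc1 | intermediate
7 | methyl (4Z)-4-{[(triethylsilyl)oxy]methyl}octa-4,7-dienoate | COC(=O)CC/C(CO[Si](CC)(CC)CC)=C/CC=C | intermediate
8 | trimethyl phosphonoacetate | COC(=O)CP(=O)(OC)OC | starting material
9 | 2-bromo-1,1-dimethoxyethane | COC(CBr)OC | starting material
10 | methyl 2-(dimethoxyphosphoryl)-4,4-dimethoxybutanoate (racemic) | COC(=O)C(CC(OC)OC)P(=O)(OC)OC | intermediate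
11 | (4Z)-4-{[(triethylsilyl)oxy]methyl}octa-4,7-dienal | O=CCC/C(CO[Si](CC)(CC)CC)=C/CC=C | intermediate
12 | methyl (2E,6Z)-2-(2,2-dimethoxyethyl)-6-{[(triethylsilyl)oxy]methyl}deca-2,6,9-trienoate | COC(=O)/C(CC(OC)OC)=C/CC/C(CO[Si](CC)(CC)CC)=C/CC=C | intermediate
13 | (2E,6Z)-2-(2,2-dimethoxyethyl)-6-{[(triethylsilyl)oxy]methyl}deca-2,6,9-trien-1-ol | OC/C(CC(OC)OC)=C/CC/C(CO[Si](CC)(CC)CC)=C/CC=C | intermediate
14 | (2E,6Z)-1-[(tert-butyldimethylsilyl)oxy]-2-(2,2-dimethoxyethyl)-6-{[(triethylsilyl)oxy]methyl}deca-2,6,9-triene | CC(C)(C)[Si](C)(C)OC/C(CC(OC)OC)=C/CC/C(CO[Si](CC)(CC)CC)=C/CC=C | intermediate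
15 | methyl 2-(bromomethyl)acrylate | C=C(CBr)C(=O)OC | starting material
16 | methyl (2Z,5Z,9E)-2-(bromomethyl)-10-{[(tert-butyldimethylsilyl)oxy]methyl}-12,12-dimethoxy-6-{[(triethylsilyl)oxy]methyl}dodeca-2,5,9-trienoate | COC(=O)/C(CBr)=C/C/C=C(\CO[Si](CC)(CC)CC)CC/C=C(\CC(OC)OC)CO[Si](C)(C)C(C)(C)C | intermediate
17 | methyl (2Z,5Z,9E)-2-(bromomethyl)-10-{[(tert-butyldimethylsilyl)oxy]methyl}-6-(hydroxymethyl)-12-oxododeca-2,5,9-trienoate | COC(=O)/C(CBr)=C/C/C=C(\CO)CC/C=C(\CC=O)CO[Si](C)(C)C(C)(C)C | intermediate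
18 | allylchromium dichloride derived from 17 (C–Br replaced by C–CrCl2; chiral ligand omitted) | COC(=O)/C(C[Cr](Cl)Cl)=C/C/C=C(\CO)CC/C=C(\CC=O)CO[Si](C)(C)C(C)(C)C | intermediate
19 | methyl 2-[(1R,2S,4E,8Z)-4-{[(tert-butyldimethylsilyl)oxy]methyl}-2-hydroxy-8-(hydroxymethyl)cyclodeca-4,8-dien-1-yl]prop-2-enoate | O[C@H]1C/C(CO[Si](C)(C)C(C)(C)C)=C\CC/C(CO)=C/C[C@@H]1C(=C)C(=O)OC | intermediate
20 | (3aR,5Z,9E,11aS)-10-{[(tert-butyldimethylsilyl)oxy]methyl}-6-(hydroxymethyl)-3-methylidene-3a,4,7,8,11,11a-hexahydrocyclodeca[b]furan-2(3H)-one | C=C1C(=O)O[C@H]2C/C(CO[Si](C)(C)C(C)(C)C)=C\CC/C(CO)=C/C[C@H]12 | intermediate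
21 | methyl (2S)-3-hydroxy-2-methylpropanoate | COC(=O)[C@@H](C)CO | starting material
22 | methyl (2S)-3-[(tert-butyldimethylsilyl)oxy]-2-methylpropanoate | COC(=O)[C@@H](C)CO[Si](C)(C)C(C)(C)C | intermediate
23 | (2S)-3-[(tert-butyldimethylsilyl)oxy]-2-methylpropanoic acid | OC(=O)[C@@H](C)CO[Si](C)(C)C(C)(C)C | intermediate
24 | [(3aR,5Z,9E,11aS)-10-{[(tert-butyldimethylsilyl)oxy]methyl}-3-methylidene-2-oxo-2,3,3a,4,7,8,11,11a-octahydrocyclodeca[b]furan-6-yl]methyl (2S)-3-[(tert-butyldimethylsilyl)oxy]-2-methylpropanoate | C=C1C(=O)O[C@H]2C/C(CO[Si](C)(C)C(C)(C)C)=C\CC/C(COC(=O)[C@@H](C)CO[Si](C)(C)C(C)(C)C)=C/C[C@H]12 | intermediate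
25 | [(3aR,5Z,9E,11aS)-10-(hydroxymethyl)-3-methylidene-2-oxo-2,3,3a,4,7,8,11,11a-octahydrocyclodeca[b]furan-6-yl]methyl (2S)-3-hydroxy-2-methylpropanoate | C=C1C(=O)O[C@H]2C/C(CO)=C\CC/C(COC(=O)[C@@H](C)CO)=C/C[C@H]12 | target

**Step count and risks**
Total step count: 14. Longest linear sequence: 11 steps (1, 2, 3, 5, 6, 7, 8, 9, 10, 13, 14).

Most likely to fail, first: step 10. The ligand-controlled ring closure is new and may give poor enantio- or diastereocontrol. The fallback gives up catalyst control and resolves through the side chain. It sets out from 17, which is cyclised with unligated CrCl2 (THF/DMF, high dilution), relying only on macrocyclic control for the trans fusion. This gives racemic material, that is 19 and 20 accompanied by the enantiomeric hydroxy ester F1 and the enantiomeric lactone F2. Esterification of the racemate with enantiopure 23 (DCC, DMAP) gives 24 together with the diastereomeric ester F3, which is removed by preparative HPLC; the route is rejoined at 24.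

Second: step 8. Cross-metathesis with a 1,1-disubstituted acrylate carrying an allylic bromide may stall. The fallback builds the bromomethyl acrylate in stages and sets out from 14. Cross-metathesis with methyl acrylate (same catalyst) gives the E-enoate F4. A tandem thia-Michael/aldol reaction (PhSLi, THF, −78 °C; then monomeric formaldehyde) gives the β-phenylsulfanyl α-hydroxymethyl ester F5. NaIO4 oxidation gives the sulfoxide F6, whose thermal syn-elimination (toluene, 80 °C) gives the 2-(hydroxymethyl)enoate F7. Appel bromination (CBr4, PPh3) rejoins the route at 16.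

Third: step 9. The β,γ-unsaturated aldehyde may conjugate, or the TBS ether may be lost, under aqueous acid. The fallback separates the two deprotections and avoids aqueous acid; it sets out from 16. Non-hydrolytic acetal cleavage (Et3SiOTf, 2,4,6-collidine, CH2Cl2, 0 °C; then H2O) gives the silyl-protected aldehyde F8 with both silyl ethers intact. Ring closure as in step 10 proceeds through the allylchromium species F9 and the hydroxy ester F10 to the triethylsilyl-protected lactone F11. PPTS in MeOH at 0 °C then removes only the triethylsilyl group and rejoins the route at 20.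

**Further compounds**
F1 | step 10 | methyl 2-[(1S,2R,4E,8Z)-4-{[(tert-butyldimethylsilyl)oxy]methyl}-2-hydroxy-8-(hydroxymethyl)cyclodeca-4,8-dien-1-yl]prop-2-enoate | O[C@@H]1C/C(CO[Si](C)(C)C(C)(C)C)=C\CC/C(CO)=C/C[C@H]1C(=C)C(=O)OC
F2 | step 10 | (3aS,5Z,9E,11aR)-10-{[(tert-butyldimethylsilyl)oxy]methyl}-6-(hydroxymethyl)-3-methylidene-3a,4,7,8,11,11a-hexahydrocyclodeca[b]furan-2(3H)-one | C=C1C(=O)O[C@@H]2C/C(CO[Si](C)(C)C(C)(C)C)=C\CC/C(CO)=C/C[C@@H]12
F3 | step 10 | [(3aS,5Z,9E,11aR)-10-{[(tert-butyldimethylsilyl)oxy]methyl}-3-methylidene-2-oxo-2,3,3a,4,7,8,11,11a-octahydrocyclodeca[b]furan-6-yl]methyl (2S)-3-[(tert-butyldimethylsilyl)oxy]-2-methylpropanoate | C=C1C(=O)O[C@@H]2C/C(CO[Si](C)(C)C(C)(C)C)=C\CC/C(COC(=O)[C@@H](C)CO[Si](C)(C)C(C)(C)C)=C/C[C@@H]12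
F4 | step 8 | methyl (2E,5Z,9E)-10-{[(tert-butyldimethylsilyl)oxy]methyl}-12,12-dimethoxy-6-{[(triethylsilyl)oxy]methyl}dodeca-2,5,9-trienoate | COC(=O)/C=C/C/C=C(\CO[Si](CC)(CC)CC)CC/C=C(\CC(OC)OC)CO[Si](C)(C)C(C)(C)C
F5 | step 8 | methyl (5Z,9E)-10-{[(tert-butyldimethylsilyl)oxy]methyl}-2-(hydroxymethyl)-12,12-dimethoxy-3-(phenylsulfanyl)-6-{[(triethylsilyl)oxy]methyl}dodeca-5,9-dienoate (diastereomer mixture) | COC(=O)C(CO)C(Sc1ccccc1)C/C=C(\CO[Si](CC)(CC)CC)CC/C=C(\CC(OC)OC)CO[Si](C)(C)C(C)(C)C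
F6 | step 8 | methyl (5Z,9E)-10-{[(tert-butyldimethylsilyl)oxy]methyl}-2-(hydroxymethyl)-12,12-dimethoxy-3-(phenylsulfinyl)-6-{[(triethylsilyl)oxy]methyl}dodeca-5,9-dienoate (diastereomer mixture) | COC(=O)C(CO)C(S(=O)c1ccccc1)C/C=C(\CO[Si](CC)(CC)CC)CC/C=C(\CC(OC)OC)CO[Si](C)(C)C(C)(C)C
F7 | step 8 | methyl (2E,5Z,9E)-10-{[(tert-butyldimethylsilyl)oxy]methyl}-2-(hydroxymethyl)-12,12-dimethoxy-6-{[(triethylsilyl)oxy]methyl}dodeca-2,5,9-trienoate | COC(=O)/C(CO)=C/C/C=C(\CO[Si](CC)(CC)CC)CC/C=C(\CC(OC)OC)CO[Si](C)(C)C(C)(C)C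
F8 | step 9 | methyl (2Z,5Z,9E)-2-(bromomethyl)-10-{[(tert-butyldimethylsilyl)oxy]methyl}-12-oxo-6-{[(triethylsilyl)oxy]methyl}dodeca-2,5,9-trienoate | COC(=O)/C(CBr)=C/C/C=C(\CO[Si](CC)(CC)CC)CC/C=C(\CC=O)CO[Si](C)(C)C(C)(C)C
F9 | step 9 | allylchromium dichloride derived from F8 (C–Br replaced by C–CrCl2; chiral ligand omitted) | COC(=O)/C(C[Cr](Cl)Cl)=C/C/C=C(\CO[Si](CC)(CC)CC)CC/C=C(\CC=O)CO[Si](C)(C)C(C)(C)C
F10 | step 9 | methyl 2-[(1R,2S,4E,8Z)-4-{[(tert-butyldimethylsilyl)oxy]methyl}-2-hydroxy-8-{[(triethylsilyl)oxy]methyl}cyclodeca-4,8-dien-1-yl]prop-2-enoate | O[C@H]1C/C(CO[Si](C)(C)C(C)(C)C)=C\CC/C(CO[Si](CC)(CC)CC)=C/C[C@@H]1C(=C)C(=O)OC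
F11 | step 9 | (3aR,5Z,9E,11aS)-10-{[(tert-butyldimethylsilyl)oxy]methyl}-3-methylidene-6-{[(triethylsilyl)oxy]methyl}-3a,4,7,8,11,11a-hexahydrocyclodeca[b]furan-2(3H)-one | C=C1C(=O)O[C@H]2C/C(CO[Si](C)(C)C(C)(C)C)=C\CC/C(CO[Si](CC)(CC)CC)=C/C[C@H]12
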